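**Retrosynthetic overview**
1. Last C–C bond: the dienyl carbinol bond, from (1Z,3E)-dienylmagnesium 28 and epoxy aldehyde 12; desilylation then gives the target.
2. Core 12 goes back through SN2 inversion at C2, Stille hydroxymethylation of the vinyl bromide and a Payne shift of an anti 5,6-oxirane to the ipso,ortho cis-diol 2, made by enzymatic dearomatisation of 4-bromobenzoic acid.
3. Feature used: ring carbon C1 of the cyclohexene is quaternary, carries the oxirane oxygen and the carbinol carbon, is flanked by the oxygenated C2 and C6, and lies para to C4 bearing CH2OH. These are the ipso carbon (with its carboxyl), the two ortho carbons and the para carbon of a 4-substituted benzoic acid.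
4. Side chain: cyclohexane ring by Ti(III) radical cyclisation of (R)-6,7-epoxygeranyl acetate; Z-trisubstituted alkene by bromoboration of propyne, Negishi coupling and iododeboronation.
5. Ring order: the core carbocycle is the arene ring of 1 (no ring closure); the oxirane is closed in step 5; the side-chain cyclohexane in step 12.

Key step: step 1

Remark on numbering: core ring C1 = carbon bearing the carboxyl-derived carbon, C2 = enzymatic secondary carbinol, C3 = CH, C4 = C–Br (later C–CH2OH), C5, C6; β = face of the C1 oxygen, α = face of the C1 carbon substituent.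
Assumption: the dioxygenase accepts 4-bromobenzoate and gives the same absolute sense as with benzoate, (1S,2R); this is to be confirmed on 2 before material is carried on.

**Core**

Step 1
Reactants: 1 4-bromobenzoic acid
Product: 2 (1S,2R)-4-bromo-1,2-dihydroxycyclohexa-3,5-diene-1-carboxylic acid
Conditions: whole cells (E. coli expressing toluate 1,2-dioxygenase XylXYZ, no cis-diol dehydrogenase), sodium 4-bromobenzoate fed, glucose, phosphate buffer pH 7, air, 30 °C
Reagents that add atoms: dioxygen, O=O
Why: The Rieske non-heme iron dioxygenase binds the carboxylate in its pocket, activates O2 at the mononuclear iron with two electrons relayed from NADH through the Rieske cluster, and delivers both oxygen atoms to the same face of the ipso and ortho carbons. The closest known reaction type is the whole-cell ipso,ortho cis-dihydroxylation of benzoate and of halo- and methylbenzoates by benzoate and toluate 1,2-dioxygenases. No ring is closed: the benzene ring of 1 becomes the cyclohexadiene, and two C–O bonds are formed. Both new stereocentres (C1 and C2) are set by the active site, cis because both oxygens come from one iron-bound dioxygen, in the (1S,2R) sense of the benzoate series. The step needs ipso,ortho regiochemistry, one absolute sense and no further oxidation; the carboxylate anchor supplies the first two (the para bromine keeps the two ortho carbons equivalent, so only the face has to be chosen), and the absence of the diol dehydrogenase prevents rearomatisation to the catechol.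

Step 2
Reactants: 2 (1S,2R)-4-bromo-1,2-dihydroxycyclohexa-3,5-diene-1-carboxylic acid
Product: 3 methyl (1S,2R)-4-bromo-1,2-dihydroxycyclohexa-3,5-diene-1-carboxylate
Conditions: TMSCHN2, MeOH/toluene, 0 °C
Reagents that add atoms: trimethylsilyldiazomethane, C[Si](C)(C)C=[N+]=[N-]
Why: Esterification of the acid with a diazoalkane is neutral and so spares the cis-diene diol, which would rearomatise by dehydration under acid, and it touches no stereocentre.

Step 3
Reactants: 3 methyl (1S,2R)-4-bromo-1,2-dihydroxycyclohexa-3,5-diene-1-carboxylate
Product: 4 1,2-O-(di-tert-butylsilanediyl) derivative of 3 (cis-fused dioxasilolane on the β face)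
Conditions: tBu2Si(OTf)2, 2,6-lutidine, CH2Cl2, −78 → 0 °C
Reagents that add atoms: di-tert-butylsilyl bis(trifluoromethanesulfonate), CC(C)(C)[Si](OS(=O)(=O)C(F)(F)F)(OS(=O)(=O)C(F)(F)F)C(C)(C)C
Why: Cyclic silylene formation across the cis-1,2-diol with the bis-triflate engages even the tertiary hydroxyl, puts a tert-butyl group over the β face, and is chosen over an acetonide because fluoride removes it without the acid that the allylic oxirane of the next step would not survive.

Step 4
Reactants: 4 1,2-O-(di-tert-butylsilanediyl) derivative of 3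
Product: 5 5α,6α-epoxide of 4 (oxirane anti to the silylene)
Conditions: mCPBA, NaHCO3, CH2Cl2, 0 → 23 °C
Reagents that add atoms: 3-chloroperoxybenzoic acid, OOC(=O)c1cccc(Cl)c1
Why: In this Prilezhaev epoxidation the peracid should take the unhalogenated C5=C6 bond over the bromine-deactivated C3=C4 bond and approach anti to the cis-fused silylene, as is usual for cis-fused arene-diol acetals, so that the new stereocentres C5 and C6 carry the oxirane on the α face, where the ester carbonyl can also hydrogen-bond the peracid.

Step 5
Reactants: 5 5α,6α-epoxide of 4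
Product: 7 methyl 4-bromo-1β,6β-epoxy-2β,5α-dihydroxycyclohex-3-ene-1-carboxylate, via epoxy diol 6 (not isolated)
Conditions: TBAF (2.2 equiv), THF, 0 °C; then K2CO3 (0.2 equiv), MeOH, 23 °C
Reagents that add atoms: none
Why: Fluoride cleaves the strained five-membered silylene, and the freed C1 alkoxide, anti-periplanar to the C6–O bond of the α-oxirane, attacks C6 with inversion in a Payne rearrangement that moves the oxirane to C1–C6 on the β face and leaves the C5 oxygen α; under catalytic base the neutral epoxy alcohols equilibrate and the trisubstituted, ester-bearing oxirane with a secondary allylic alcohol should be the more stable, while the C2 hydroxyl is syn to the new oxirane and cannot take part.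

Step 6
Reactants: 7 methyl 4-bromo-1β,6β-epoxy-2β,5α-dihydroxycyclohex-3-ene-1-carboxylate
Product: 8 methyl 1β,6β-epoxy-2β,5α-dihydroxy-4-(hydroxymethyl)cyclohex-3-ene-1-carboxylate
Conditions: Bu3SnCH2OH, Pd(PPh3)4 (10 mol%), 1,4-dioxane, 90 °C
Reagents that add atoms: (tributylstannyl)methanol, CCCC[Sn](CCCC)(CCCC)CO
Why: Stille coupling of the vinyl bromide with the hydroxymethyl stannane runs under neutral conditions that leave the ester, the free hydroxyls and the no longer allylic oxirane untouched, and it forms no stereocentre.

Step 7
Reactants: 8 methyl 1β,6β-epoxy-2β,5α-dihydroxy-4-(hydroxymethyl)cyclohex-3-ene-1-carboxylate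
Product: 9 5-O,4-CH2O-(di-tert-butylsilanediyl) derivative of 8 with free 2β-hydroxyl
Conditions: tBu2Si(OTf)2 (1.05 equiv), 2,6-lutidine, CH2Cl2, −78 → 0 °C
Reagents that add atoms: di-tert-butylsilyl bis(trifluoromethanesulfonate), CC(C)(C)[Si](OS(=O)(=O)C(F)(F)F)(OS(=O)(=O)C(F)(F)F)C(C)(C)C
Why: In this silylene protection of a 1,3-diol only the primary CH2OH oxygen and the adjacent C5 hydroxyl can close a six-membered dioxasilinane (the C2 hydroxyl is trans to the CH2OH across C3=C4 and cannot bridge), so one equivalent of reagent leaves the C2 hydroxyl free.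

Step 8
Reactants: 9 5-O,4-CH2O-(di-tert-butylsilanediyl) derivative of 8 with free 2β-hydroxyl
Product: 10 2α-(4-nitrobenzoate) of the C2 epimer of 9
Conditions: 4-nitrobenzoic acid, PPh3, DIAD, toluene, 0 → 23 °C
Reagents that add atoms: 4-nitrobenzoic acid, OC(=O)c1ccc(cc1)[N+](=O)[O-]
Why: In this Mitsunobu reaction the oxyphosphonium at C2 is displaced by the carboxylate in an SN2 step with inversion, turning the β carbinol into the α ester; elimination has no available hydrogen (C1 is an oxirane carbon, C3 is sp2), ionisation is disfavoured by the electron-poor oxirane next door, SN2′ would have to occur at the fully substituted C4, and displacement is preferred to oxidation and reduction because hydride tends to add to flat 2,3-epoxy enones anti to the oxirane oxygen, which would restore the β alcohol.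

Step 9
Reactants: 10 2α-(4-nitrobenzoate) of the C2 epimer of 9
Product: 11 2α-alcohol (C2 epimer of 9)
Conditions: K2CO3 (0.2 equiv), MeOH, 0 °C
Reagents that add atoms: none
Why: Base-catalysed transesterification removes the activated aryl ester as its methyl ester at 0 °C, where exchange at the methyl ester is degenerate, the six-membered silylene is stable, and the C2 alkoxide has neither the time nor the driving force to attack the fully substituted C1 of the oxirane.

Step 10
Reactants: 11 2α-alcohol (C2 epimer of 9)
Product: 12 1β,6β-epoxy-2α-hydroxy aldehyde (CHO on C1 and silylene retained)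
Conditions: DIBAL-H (2.2 equiv), CH2Cl2, −78 °C; Rochelle salt work-up
Reagents that add atoms: none
Why: In this partial ester reduction the first equivalent of DIBAL-H turns the hydroxyl into an aluminium alkoxide and the chelated aluminium hemiacetal of the α-oxygenated, quaternary ester persists at −78 °C until hydrolysis, so the aldehyde, which has no α-hydrogen, is released without over-reduction or epimerisation.

**Side chain**

Step 11
Reactants: 13 geranyl acetate
Product: 14 (R)-6,7-epoxygeranyl acetate
Conditions: D-fructose-derived Shi ketone (30 mol%), Oxone, K2CO3, Bu4NHSO4, MeCN/dimethoxymethane/aq buffer pH 10.5, 0 °C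
Reagents that add atoms: potassium peroxymonosulfate (Oxone), [K+].[O-]S(=O)(=O)OO
Why: In the Shi asymmetric epoxidation the chiral dioxirane takes the electron-rich 6,7-alkene over the 2,3-alkene deactivated by the allylic acetate, and the D-fructose-derived ketone delivers oxygen through its spiro transition state to the face that gives the (R)-epoxide of a trisubstituted alkene.

Step 12
Reactants: 14 (R)-6,7-epoxygeranyl acetate
Product: 15 [(1S,3R)-3-hydroxy-2,2-dimethyl-6-methylidenecyclohexyl]methyl acetate (OH and CH2OAc cis)
Conditions: Cp2TiCl2 (2.2 equiv), Mn dust, THF, 23 °C, slow addition of 14; aq HCl work-up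
Reagents that add atoms: none
Why: In this titanocene(III)-mediated radical cyclisation, homolytic opening of the epoxide at the tertiary carbon gives a β-titanoxy radical that closes 6-endo onto the E-alkene through a chair in which the C–O bond and the CH2OAc group are both equatorial (cis on the ring, so the new CH centre is set from the epoxide centre), and trapping of the tertiary radical by a second Cp2TiCl followed by β-hydride loss gives the exocyclic methylene.

Step 13
Reactants: 15 [(1S,3R)-3-hydroxy-2,2-dimethyl-6-methylidenecyclohexyl]methyl acetate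
Product: 16 triethylsilyl ether of 15
Conditions: TESCl, imidazole, DMF, 23 °C
Reagents that add atoms: chlorotriethylsilane, CC[Si](Cl)(CC)CC
Why: Silylation of the secondary alcohol gives a triethylsilyl ether that survives the base, oxidant and organometallic steps ahead and is removed together with the silylene at the end.

Step 14
Reactants: 16 triethylsilyl ether of 15
Product: 17 [(1S,3R)-2,2-dimethyl-6-methylidene-3-(triethylsilyloxy)cyclohexyl]methanol
Conditions: K2CO3, MeOH, 23 °C
Reagents that add atoms: none
Why: Methanolysis of the primary acetate with catalytic carbonate leaves the hindered secondary silyl ether untouched.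

Step 15
Reactants: 17 [(1S,3R)-2,2-dimethyl-6-methylidene-3-(triethylsilyloxy)cyclohexyl]methanol
Product: 18 (1S,3R)-2,2-dimethyl-6-methylidene-3-(triethylsilyloxy)cyclohexane-1-carbaldehyde
Conditions: Dess–Martin periodinane, NaHCO3, CH2Cl2, 0 °C
Reagents that add atoms: none
Why: Dess–Martin oxidation under bicarbonate buffer gives the β,γ-unsaturated aldehyde without acid or base strong enough to epimerise the α-centre or move the exocyclic alkene into conjugation.

Step 16
Reactants: 18 (1S,3R)-2,2-dimethyl-6-methylidene-3-(triethylsilyloxy)cyclohexane-1-carbaldehyde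
Product: 19 (E)-vinyl iodide (CHO of 18 replaced by (E)-CH=CHI)
Conditions: CrCl2, CHI3, THF, 0 °C
Reagents that add atoms: iodoform, IC(I)I
Why: In the Takai olefination the geminal dichromium species from iodoform adds to the aldehyde and eliminates to the (E)-vinyl iodide under non-basic conditions that preserve the α-stereocentre.

Step 17
Reactants: 20 propyne
Product: 22 (Z)-2-bromoprop-1-enylboronic acid pinacol ester, via dibromoborane 21 (not isolated)
Conditions: BBr3, CH2Cl2, −78 → 23 °C; then pinacol
Reagents that add atoms: boron tribromide, BrB(Br)Br; pinacol, CC(C)(O)C(C)(C)O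
Why: Bromoboration of the terminal alkyne is a syn addition with boron at the terminal carbon, so bromine and boron end cis, and ligand exchange with pinacol gives the storable (Z)-bromoalkenyl boronate.

Step 18
Reactants: 19 (E)-vinyl iodide; 22 (Z)-2-bromoprop-1-enylboronic acid pinacol ester
Product: 25 (1Z,3E)-2-methyl-4-(cyclohexyl)buta-1,3-dienylboronic acid pinacol ester, via alkenyllithium 23 (not isolated), via alkenylzinc bromide 24 (not isolated)
Conditions: 19, t-BuLi (2.0 equiv), Et2O, −78 °C; ZnBr2, THF; then 22, Pd(tBu3P)2 (2 mol%), THF, 23 °C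
Reagents that add atoms: none
Why: Iodine–lithium exchange and transmetalation give the (E)-alkenylzinc with retention, and Negishi coupling occurs at the C–Br bond of 22 with retention while the boronate is inert without base, so the incoming alkenyl carbon ends cis to boron and the trisubstituted alkene is Z.

Step 19
Reactants: 25 (1Z,3E)-dienylboronic acid pinacol ester
Product: 26 (1Z,3E)-dienyl iodide (Bpin of 25 replaced by I)
Conditions: I2, NaOH, THF/H2O, 0 °C
Reagents that add atoms: iodine, II
Why: Iododeboronation of the alkenylboronate ate complex with iodine and hydroxide proceeds with retention of alkene geometry.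

**Coupling and deprotection**

Step 20
Reactants: 26 (1Z,3E)-dienyl iodide; 12 1β,6β-epoxy-2α-hydroxy aldehyde
Product: 30 coupled (S)-dienyl carbinol (silylene and triethylsilyl ether retained), via dienyllithium 27 (not isolated), via dienylmagnesium bromide 28 (not isolated), via magnesium alkoxide 29 (not isolated)
Conditions: 26, t-BuLi (2.0 equiv), Et2O, −78 °C; MgBr2·OEt2; 12 pretreated with t-BuMgCl (1.0 equiv), THF, −78 °C; combine, −78 → −40 °C; aq NH4Cl
Reagents that add atoms: none
Why: In this chelation-controlled Grignard addition the chloromagnesium alkoxide on C2, cis to the formyl group, binds the aldehyde oxygen in a six-membered chelate that holds the carbonyl syn to C2, and the (Z)-dienylmagnesium (formed with retention) attacks the more open face on the side of the oxirane oxygen, away from C6–H and the silylene-bearing α side, which should give the (S)-carbinol, while the quaternary α-carbon excludes enolisation.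

Step 21
Reactants: 30 coupled (S)-dienyl carbinol
Product: 31 target CNP0357844.1
Conditions: HF·pyridine, excess pyridine, THF, 0 → 23 °C
Reagents that add atoms: none
Why: Fluoride cleavage of the Si–O bonds with pyridine-buffered HF removes the silylene and the triethylsilyl ether without acid or base strong enough to ionise the dienyl carbinol or start Payne migration of the oxirane, and no stereocentre is affected.

**Compound list**
1 | 4-bromobenzoic acid | OC(=O)c1ccc(Br)cc1 | starting material
2 | (1S,2R)-4-bromo-1,2-dihydroxycyclohexa-3,5-diene-1-carboxylic acid (cis-diol) | OC(=O)[C@]1(O)C=CC(Br)=C[C@H]1O | intermediate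
3 | methyl (1S,2R)-4-bromo-1,2-dihydroxycyclohexa-3,5-diene-1-carboxylate | COC(=O)[C@]1(O)C=CC(Br)=C[C@H]1O | intermediate
4 | 1,2-O-(di-tert-butylsilanediyl) derivative of 3, cis-fused on the β face | COC(=O)[C@]12C=CC(Br)=C[C@H]1O[Si](C(C)(C)C)(C(C)(C)C)O2 | intermediate
5 | 5α,6α-epoxide of 4 (oxirane anti to the silylene) | COC(=O)[C@]12[C@@H]3O[C@@H]3C(Br)=C[C@H]1O[Si](C(C)(C)C)(C(C)(C)C)O2 | intermediate
6 | methyl 4-bromo-5α,6α-epoxy-1β,2β-dihydroxycyclohex-3-ene-1-carboxylate (not isolated) | COC(=O)[C@]1(O)[C@@H]2O[C@@H]2C(Br)=C[C@H]1O | intermediate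
7 | methyl 4-bromo-1β,6β-epoxy-2β,5α-dihydroxycyclohex-3-ene-1-carboxylate | COC(=O)[C@]12O[C@H]1[C@H](O)C(Br)=C[C@H]2O | intermediate
8 | methyl 1β,6β-epoxy-2β,5α-dihydroxy-4-(hydroxymethyl)cyclohex-3-ene-1-carboxylate | COC(=O)[C@]12O[C@H]1[C@H](O)C(CO)=C[C@H]2O | intermediate
9 | 8 with the C5α oxygen and the CH2O oxygen bridged by di-tert-butylsilanediyl; 2β-OH free | COC(=O)[C@]12O[C@H]1[C@H](O[Si](C(C)(C)C)(C(C)(C)C)OC3)C3=C[C@H]2O | intermediate
10 | C2 epimer of 9 as its 2α-(4-nitrobenzoate) | COC(=O)[C@]12O[C@H]1[C@H](O[Si](C(C)(C)C)(C(C)(C)C)OC3)C3=C[C@@H]2OC(=O)c4ccc(cc4)[N+](=O)[O-] | intermediate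
11 | C2 epimer of 9 (2α-OH, anti to the oxirane) | COC(=O)[C@]12O[C@H]1[C@H](O[Si](C(C)(C)C)(C(C)(C)C)OC3)C3=C[C@@H]2O | intermediate
12 | aldehyde from 11 (CHO on C1, 2α-OH free, silylene retained) | O=C[C@]12O[C@H]1[C@H](O[Si](C(C)(C)C)(C(C)(C)C)OC3)C3=C[C@@H]2O | intermediate
13 | geranyl acetate | CC(C)=CCC/C(C)=C/COC(C)=O | starting material
14 | (R)-6,7-epoxygeranyl acetate | CC1(C)O[C@@H]1CC/C(C)=C/COC(C)=O | intermediate
15 | [(1S,3R)-3-hydroxy-2,2-dimethyl-6-methylidenecyclohexyl]methyl acetate (OH and CH2OAc cis) | C=C1CC[C@@H](O)C(C)(C)[C@H]1COC(C)=O | intermediate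
16 | triethylsilyl ether of 15 | C=C1CC[C@@H](O[Si](CC)(CC)CC)C(C)(C)[C@H]1COC(C)=O | intermediate
17 | [(1S,3R)-2,2-dimethyl-6-methylidene-3-(triethylsilyloxy)cyclohexyl]methanol | C=C1CC[C@@H](O[Si](CC)(CC)CC)C(C)(C)[C@H]1CO | intermediate
18 | (1S,3R)-2,2-dimethyl-6-methylidene-3-(triethylsilyloxy)cyclohexane-1-carbaldehyde | C=C1CC[C@@H](O[Si](CC)(CC)CC)C(C)(C)[C@H]1C=O | intermediate
19 | (E)-vinyl iodide: CHO of 18 replaced by (E)-CH=CHI | C=C1CC[C@@H](O[Si](CC)(CC)CC)C(C)(C)[C@H]1/C=C/I | intermediate
20 | propyne | CC#C | starting material
21 | (Z)-2-bromoprop-1-enyldibromoborane (not isolated) | C/C(Br)=C/B(Br)Br | intermediate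
22 | (Z)-2-bromoprop-1-enylboronic acid pinacol ester | C/C(Br)=C/B1OC(C)(C)C(C)(C)O1 | intermediate
23 | (E)-alkenyllithium from 19 (not isolated) | C=C1CC[C@@H](O[Si](CC)(CC)CC)C(C)(C)[C@H]1/C=C/[Li] | intermediate
24 | (E)-alkenylzinc bromide from 23 (not isolated) | C=C1CC[C@@H](O[Si](CC)(CC)CC)C(C)(C)[C@H]1/C=C/[Zn]Br | intermediate
25 | (1Z,3E)-dienylboronic acid pinacol ester (ring–CH=CH–C(CH3)=CH–Bpin, Bpin cis to the vinyl group) | C=C1CC[C@@H](O[Si](CC)(CC)CC)C(C)(C)[C@H]1/C=C/C(C)=C\B1OC(C)(C)C(C)(C)O1 | intermediate
26 | (1Z,3E)-dienyl iodide | C=C1CC[C@@H](O[Si](CC)(CC)CC)C(C)(C)[C@H]1/C=C/C(C)=C\I | intermediate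
27 | (1Z,3E)-dienyllithium (not isolated) | C=C1CC[C@@H](O[Si](CC)(CC)CC)C(C)(C)[C@H]1/C=C/C(C)=C\[Li] | intermediate
28 | (1Z,3E)-dienylmagnesium bromide (not isolated) | C=C1CC[C@@H](O[Si](CC)(CC)CC)C(C)(C)[C@H]1/C=C/C(C)=C\[Mg]Br | intermediate
29 | chloromagnesium 2α-alkoxide of 12 (not isolated) | O=C[C@]12O[C@H]1[C@H](O[Si](C(C)(C)C)(C(C)(C)C)OC3)C3=C[C@@H]2O[Mg]Cl | intermediate
30 | coupled (S)-carbinol, silylene and triethylsilyl ether retained | C=C1CC[C@@H](O[Si](CC)(CC)CC)C(C)(C)[C@H]1/C=C/C(C)=C\[C@H](O)[C@]12O[C@H]1[C@H](O[Si](C(C)(C)C)(C(C)(C)C)OC3)C3=C[C@@H]2O | intermediate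
31 | CNP0357844.1 | C=C1CC[C@@H](O)C(C)(C)[C@H]1/C=C/C(C)=C\[C@H](O)[C@]12O[C@H]1[C@H](O)C(CO)=C[C@@H]2O | target

**Step count**
Total: 21 steps. Longest linear sequence: 12 steps (steps 1–10, 20, 21).

**Steps most likely to fail**

Step 4. The peracid may be delivered to the β face or without selectivity, because the α face carries the ester on the allylic quaternary carbon; a β-oxirane cannot undergo the Payne shift. The fallback sets out from 2 and comes back at 7, and uses the carboxyl group, which sits on the α face, to deliver the oxygen. Iodolactonisation of 2 (I2, NaHCO3, CH2Cl2/H2O, 0 °C) should give the iodo β-lactone F1 by anti addition, with the carboxylate oxygen on C6 from the α face and iodine β on C5. K2CO3 in MeOH then opens the lactone to the methyl ester, the freed C6 α-alkoxide displaces the trans iodide to form the α-oxirane 6, and 6 shifts to 7 in the same flask. A γ-lactone closed at C5 with iodine on C6 would converge on the same oxirane.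

Step 8. Displacement at C2 may stall because the neighbouring C1 is fully substituted, or be diverted to SN2′ attack. The fallback sets out from 9 and comes back at 11, and replaces displacement by facial selection. Oxidation of the C2 alcohol with Dess–Martin periodinane gives the enone F2, and 1,2-reduction with NaBH4/CeCl3 in MeOH at −78 °C (Luche) gives 11 only if hydride enters on the β face. The ester on C1 and the silylene oxygen on C5, both α, are the elements that would steer it there; alcohol 9 formed by the other mode of attack is recycled.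

Step 20. Facial selectivity at the aldehyde may be poor if a five-membered chelate through the oxirane oxygen competes with the six-membered alkoxide chelate and exposes the other face. The fallback sets out from 11 and comes back at 31, and sets the carbinol by reduction instead of addition. Silylation of the C2 hydroxyl (TBSOTf, 2,6-lutidine) gives the silyl ether F3, and DIBAL-H at −78 °C gives the aldehyde F4. Addition of dienyllithium 27 gives the carbinol F5 as whatever mixture forms, and Dess–Martin oxidation gives the dienone F6 (kept cold and dark). Reduction with Zn(BH4)2 in Et2O at −20 °C should then give the (S)-carbinol F7: zinc bridges the carbonyl and oxirane oxygens and hydride enters from the side of C2, away from the oxirane CH, the usual course to anti epoxy alcohols. HF·pyridine/pyridine then gives 31.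

Further compounds
F1 | step 4 | iodo β-lactone of 2: lactone oxygen α on C6, iodine β on C5, 1β,2β-diol retained | O=C1O[C@@H]2[C@@H](I)C(Br)=C[C@@H](O)[C@]12O
F2 | step 8 | C2 ketone (enone) from 9 | COC(=O)[C@]12O[C@H]1[C@H](O[Si](C(C)(C)C)(C(C)(C)C)OC3)C3=CC2=O
F3 | step 20 | 2α-O-tert-butyldimethylsilyl ether of 11 | COC(=O)[C@]12O[C@H]1[C@H](O[Si](C(C)(C)C)(C(C)(C)C)OC3)C3=C[C@@H]2O[Si](C)(C)C(C)(C)C
F4 | step 20 | aldehyde from F3 | O=C[C@]12O[C@H]1[C@H](O[Si](C(C)(C)C)(C(C)(C)C)OC3)C3=C[C@@H]2O[Si](C)(C)C(C)(C)C
F5 | step 20 | dienyl carbinol from F4 and 27, carbinol configuration undefined | C=C1CC[C@@H](O[Si](CC)(CC)CC)C(C)(C)[C@H]1/C=C/C(C)=C\C(O)[C@]12O[C@H]1[C@H](O[Si](C(C)(C)C)(C(C)(C)C)OC3)C3=C[C@@H]2O[Si](C)(C)C(C)(C)C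
F6 | step 20 | (2Z,4E)-dienone from F5 | C=C1CC[C@@H](O[Si](CC)(CC)CC)C(C)(C)[C@H]1/C=C/C(C)=C\C(=O)[C@]12O[C@H]1[C@H](O[Si](C(C)(C)C)(C(C)(C)C)OC3)C3=C[C@@H]2O[Si](C)(C)C(C)(C)C
F7 | step 20 | (S)-carbinol from F6, all silyl groups retained | C=C1CC[C@@H](O[Si](CC)(CC)CC)C(C)(C)[C@H]1/C=C/C(C)=C\[C@H](O)[C@]12O[C@H]1[C@H](O[Si](C(C)(C)C)(C(C)(C)C)OC3)C3=C[C@@H]2O[Si](C)(C)C(C)(C)C
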